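If each exchange in a flask spends one incoming ligand, I count what the charge can pay for before I integrate anything.

| flask | starting complex | incoming ligand | scavenger | time |
|---|---|---|---|---|
| delta | 0.30 M | 0.285 M | 0.360 M | 20 min |
| beta | 0.30 M | 0.285 M | 0.720 M | 20 min |

    complex with one exchanged + incoming ligand ⇌ leaving ligand + complex with two exchanged (K1 = 0.97, k1 = 0.050 M⁻¹ s⁻¹)
    complex with two exchanged + incoming ligand ⇌ leaving ligand + complex with three exchanged (K2 = 1.0, k2 = 0.073 M⁻¹ s⁻¹)
    complex with three exchanged + incoming ligand ⇌ leaving ligand + complex with four exchanged (K3 = 3.0, k3 = 1.1 M⁻¹ s⁻¹)
    scavenger + leaving ligand → scavenged by-product (k4 = 27 M⁻¹ s⁻¹)
    leaving ligand + starting complex ⇌ idle adduct, settled at all times (K5 = 3.3 M⁻¹)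
    starting complex + incoming ligand ⇌ leaving ligand + complex with one exchanged (K6 = 1.6, k6 = 0.43 M⁻¹ s⁻¹)

* part of the starting complex that has reacted at the end, delta
* part of the starting complex that has reacted at the end, beta
* what raising the concentration of scavenger from its lowest to its highest value here does to the part of the starting complex that has reacted (changes below 5 percentage points count as none) (no change / it rises / it falls)

- leaving ligand is meant together with its idle adduct
- run time (delta): 20 min

Each exchange also frees one leaving ligand, but the scavenger charged in delta exceeds the incoming ligand, and beta holds more scavenger still, so I set the back steps aside in both flasks. I call the turnover count the incoming ligand charged per starting complex charged, 0.950. The bench rule says one turnover, one complex reacted, which promises 95.0%. The clock should not matter much, because even the first step's successor has a half-life of 0.81 min as charged, short against the run.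

The rule assumes that every ligand finds starting complex, but complex with one exchanged competes for it. The selectivity factor, the first exchange's rate constant over the second's, is 8.60. The two rates therefore draw level when 89.6% has reacted, and the turnover count lies beyond that border, but the diversion does not wait for the border: in my reckoning it grows from the start, so I sum it from there. I add up the ratio of the two rates along the way to the border, taking complex with one exchanged equal to what has reacted, and 0.159 turnovers are diverted. That gives 79.1% for delta and 79.1% for beta, with incoming ligand as the limiting reagent. Since the extra scavenger buys no extra turnovers, my trend is no change.

The forecast gives 82.6% for delta, 83% for beta and no change, holding that “the outcome is set by ligand exhaustion, not by time”. Its figure is higher than mine.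

The simulation gives 82.9% for delta, 83.0% for beta and no change, a difference of 0.13 percentage points. Incoming ligand stands at 0% at the end of delta, and 200 min still shows 82.9%. Of the 0.950 turnovers in delta, 0.121 per complex did not go into first exchanges, and complex with two exchanged holds 9.19% of the charge.

Delta with 0.75 M of starting complex has 0.380 turnovers, inside the border. The same sum, stopped there, diverts 0.0114 and predicts 36.9%. That flask computes to 36.9%.

The constants used here belong to no real substance; the rest is arithmetic.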